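**Plan**

- Numbering: chain C1 (acetoxymethylene) to C9, C3' the acetoxymethyl carbon on C3, ring C10 (stereocentre) to C15 (gem-dimethyl carbon), ring methyl on C11.
- Enabling feature: the cyclohexene ring C10–C15 is one head-to-tail isoprene unit. Its quaternary C15 is bonded to the allylic methine C10 and its alkene lies at C11=C12, which is what remains when a protonated terminal prenyl group (C14=C15) is captured by a C10=C11 alkene and a C12 proton is lost.
- Retrosynthetic cuts, in order: the C10–C15 ring bond (to the acyclic 2Z,6E,10E tetraene diacetate), the two acetyl C–O bonds, the C1 oxidation level (to a 4-alkylbutenolide), the C3–C4 bond (sp2–sp3 Suzuki–Miyaura coupling of tetronic acid triflate with a homofarnesyl borane), and the C4=C5 bond (methylenation of farnesal).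
- Forward: farnesol supplies C5–C15 and their methyl groups, methylenation adds C4, tetronic acid brings C1–C3 and C3' and is joined at C3–C4, the head group is reduced and acetylated, and the only ring is closed last by an engineered squalene–hopene cyclase.
- Stereochemistry: 6E and 10E come from (2E,6E)-farnesol, 2Z is fixed by the butenolide ring before it is opened, and C10 (S) is set by the cyclase, which folds the terminal unit as it does for ring A of hopene.

Key step: step 7

Remark: a cyclase variant with the product profile needed in step 7 is assumed to be obtainable by active-site mutagenesis and screening; (S)-α-ionone, used only in a fallback, is assumed purchasable in enantiopure form or accessible by the known lipase resolution of α-ionol.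

**Route**

Step 1
Reactants: 1 (2E,6E)-farnesol
Product: 2 (2E,6E)-farnesal
Conditions: TEMPO (10 mol%), PhI(OAc)2 (1.1 equiv), CH2Cl2, rt
Reagents that add atoms: none
Why: Oxoammonium-mediated (TEMPO) oxidation of a primary allylic alcohol stops at the enal under non-acidic conditions and should leave the 2E geometry and the two other trisubstituted alkenes untouched.

Step 2
Reactants: 2 (2E,6E)-farnesal
Product: 3 (3E,7E)-4,8,12-trimethyltrideca-1,3,7,11-tetraene
Conditions: Ph3PCH3Br, KOtBu, THF, 0 °C; then 2, −78 °C to 0 °C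
Reagents that add atoms: methyltriphenylphosphonium bromide, C[P+](c1ccccc1)(c1ccccc1)c1ccccc1.[Br-]
Why: Wittig methylenation with the non-stabilised ylide adds C4 by 1,2-attack on the enal, and addition of the aldehyde at low temperature limits γ-deprotonation that would scramble the adjacent E alkene.

Step 3
Reactants: 4 tetronic acid
Product: 5 5-oxo-2,5-dihydrofuran-3-yl trifluoromethanesulfonate (tetronic acid triflate)
Conditions: Tf2O, iPr2NEt, CH2Cl2, −78 °C
Reagents that add atoms: trifluoromethanesulfonic anhydride, O=S(=O)(OS(=O)(=O)C(F)(F)F)C(F)(F)F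
Why: Enol triflate formation, in which tetronic acid reacts through its enol (a vinylogous carboxylic acid) and is sulfonylated on oxygen to give the sp2 electrophile for the coupling.

Step 4
Reactants: 3 (3E,7E)-4,8,12-trimethyltrideca-1,3,7,11-tetraene; 5 5-oxo-2,5-dihydrofuran-3-yl trifluoromethanesulfonate
Product: 7 4-[(3E,7E)-4,8,12-trimethyltrideca-3,7,11-trien-1-yl]furan-2(5H)-one, via B-homofarnesyl-9-BBN 6 (not isolated)
Conditions: 9-BBN (1.05 equiv), THF, 0 °C to rt; then 5, PdCl2(dppf) (5 mol%), aq. K3PO4, THF/DMF, rt to 50 °C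
Reagents that add atoms: none
Why: 9-BBN hydroborates only the monosubstituted terminal alkene of the diene with boron on the terminal carbon, and the B-alkyl Suzuki–Miyaura coupling of the resulting borane with the electron-poor enol triflate forms the C3–C4 bond, the wide bite angle of dppf disfavouring β-hydride elimination.

Step 5
Reactants: 7 4-[(3E,7E)-4,8,12-trimethyltrideca-3,7,11-trien-1-yl]furan-2(5H)-one
Product: 9 (2Z)-2-[(3E,7E)-4,8,12-trimethyltrideca-3,7,11-trien-1-yl]but-2-ene-1,4-diol, via aluminated lactol 8 (not isolated)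
Conditions: iBu2AlH (4 equiv), CH2Cl2, −78 °C to 0 °C; aq. potassium sodium tartrate work-up
Reagents that add atoms: none
Why: Hydride reduction of the lactone with excess iBu2AlH proceeds by 1,2-delivery through the lactol to the ring-opened diol, so the C2=C3 alkene keeps the cis arrangement of C1 and C3' that the ring imposed (2Z).

Step 6
Reactants: 9 (2Z)-2-[(3E,7E)-4,8,12-trimethyltrideca-3,7,11-trien-1-yl]but-2-ene-1,4-diol
Product: 10 (2Z,6E,10E)-3-(acetoxymethyl)-7,11,15-trimethylhexadeca-2,6,10,14-tetraen-1-yl acetate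
Conditions: Ac2O, pyridine, DMAP (cat.), CH2Cl2, 0 °C to rt
Reagents that add atoms: acetic anhydride, CC(=O)OC(C)=O
Why: DMAP-catalysed acetylation of two unhindered primary allylic alcohols, which touches no alkene.

Step 7
Reactants: 10 (2Z,6E,10E)-3-(acetoxymethyl)-7,11,15-trimethylhexadeca-2,6,10,14-tetraen-1-yl acetate
Product: 11 (2Z,6E)-3-(acetoxymethyl)-7-methyl-9-[(1S)-2,6,6-trimethylcyclohex-2-en-1-yl]nona-2,6-dien-1-yl acetate (CNP0186001.2)
Conditions: engineered squalene–hopene cyclase from Alicyclobacillus acidocaldarius (heat-purified, detergent-solubilised), 0.2% Triton X-100, citric acid/NaOH buffer pH 6.0, 30–45 °C; extraction, then chromatography on AgNO3-impregnated silica gel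
Reagents that add atoms: none
Why: Proposed new method: the catalytic aspartic acid of the DXDD motif at the bottom of the active site protonates C14 of the terminal C14=C15 alkene, the C15 cation is captured by C10 of the 10E alkene to form the C10–C15 bond, and the C11 cation loses a C12 proton to an enzyme-bound base, leaving the C11=C12 ring alkene. The closest known reaction type is the protonation-initiated monocyclisation of geranylacetone-type and homofarnesol-type polyenes by engineered squalene–hopene cyclases; new here is the stop after one ring with endocyclic proton loss on a C20 diacetate. The cyclohexene ring closes in a 6-endo mode, both carbons of the attacked alkene (C10 and C11) ending up in the ring. The single new stereocentre, C10, is set by the enzyme, which holds the terminal unit in the chair-like fold used for ring A of hopene so that C15 adds to one face of the C10=C11 bond and gives (S), the trans geometry of that alkene placing C9 equatorial. The step needs initiation at the terminal alkene only, a stop after one ring and loss of the C12 proton in preference to attack by C6=C7 or methyl deprotonation; the substrate secures the first because only its all-hydrocarbon prenyl head reaches the acid while the electron-poor C2=C3 alkene and the capped, non-nucleophilic oxygens lie at the far end, and the other two must come from bulky residues placed in the pocket for the second ring (for example at tyrosine 420, glycine 600 or leucine 607) and from the position of the base. Heat purification of the thermostable enzyme removes host esterases that could cleave the acetates.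

**Compound list**

1 | (2E,6E)-farnesol | CC(C)=CCC/C(C)=C/CC/C(C)=C/CO | starting material
2 | (2E,6E)-farnesal | CC(C)=CCC/C(C)=C/CC/C(C)=C/C=O | intermediate
3 | (3E,7E)-4,8,12-trimethyltrideca-1,3,7,11-tetraene | CC(C)=CCC/C(C)=C/CC/C(C)=C/C=C | intermediate
4 | tetronic acid (furan-2,4(3H,5H)-dione) | O=C1CC(=O)CO1 | starting material
5 | 5-oxo-2,5-dihydrofuran-3-yl trifluoromethanesulfonate | O=C1C=C(OS(=O)(=O)C(F)(F)F)CO1 | intermediate
6 | 9-[(3E,7E)-4,8,12-trimethyltrideca-3,7,11-trien-1-yl]-9-borabicyclo[3.3.1]nonane (not isolated) | CC(C)=CCC/C(C)=C/CC/C(C)=C/CCB1C2CCCC1CCC2 | intermediate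
7 | 4-[(3E,7E)-4,8,12-trimethyltrideca-3,7,11-trien-1-yl]furan-2(5H)-one | O=C1C=C(CC/C=C(\C)CC/C=C(\C)CCC=C(C)C)CO1 | intermediate
8 | 4-[(3E,7E)-4,8,12-trimethyltrideca-3,7,11-trien-1-yl]-2,5-dihydrofuran-2-ol, held as its diisobutylaluminium alkoxide (not isolated) | OC1C=C(CC/C=C(\C)CC/C=C(\C)CCC=C(C)C)CO1 | intermediate
9 | (2Z)-2-[(3E,7E)-4,8,12-trimethyltrideca-3,7,11-trien-1-yl]but-2-ene-1,4-diol | OC/C=C(/CC/C=C(\C)CC/C=C(\C)CCC=C(C)C)CO | intermediate
10 | (2Z,6E,10E)-3-(acetoxymethyl)-7,11,15-trimethylhexadeca-2,6,10,14-tetraen-1-yl acetate | CC(=O)OC/C=C(/CC/C=C(\C)CC/C=C(\C)CCC=C(C)C)COC(C)=O | intermediate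
11 | (2Z,6E)-3-(acetoxymethyl)-7-methyl-9-[(1S)-2,6,6-trimethylcyclohex-2-en-1-yl]nona-2,6-dien-1-yl acetate (CNP0186001.2) | CC(=O)OC/C=C(/CC/C=C(\C)CC[C@@H]1C(C)=CCCC1(C)C)COC(C)=O | target

**Step count and risks**

Total steps: 7. Longest linear sequence: 6 (steps 1, 2, 4, 5, 6, 7 from farnesol); step 3 is a one-step side branch.

1. Step 7. What may go wrong: no turnover because the diacetate tail is not accommodated, cyclisation running on to a second ring through C6=C7, proton loss towards the exocyclic or tetrasubstituted alkene, or poor facial control at C10. The fallback uses known chemistry throughout, sets out from triflate 5 and returns at target 11; the ring is taken from the chiral pool instead of being closed. (3E)-4-[(1S)-2,6,6-Trimethylcyclohex-2-en-1-yl]but-3-en-2-one F1 ((S)-α-ionone) is reduced at the enone alkene with [(Ph3P)CuH]6 to 4-[(1S)-2,6,6-trimethylcyclohex-2-en-1-yl]butan-2-one F2. Horner–Wadsworth–Emmons olefination with triethyl phosphonoacetate and NaH should give, after chromatographic removal of the 2Z isomer, ethyl (2E)-3-methyl-5-[(1S)-2,6,6-trimethylcyclohex-2-en-1-yl]pent-2-enoate F3, which iBu2AlH reduces to (2E)-3-methyl-5-[(1S)-2,6,6-trimethylcyclohex-2-en-1-yl]pent-2-en-1-ol F4. This alcohol is then handled like farnesol in the main route: TEMPO/PhI(OAc)2 to (2E)-3-methyl-5-[(1S)-2,6,6-trimethylcyclohex-2-en-1-yl]pent-2-enal F5, Wittig methylenation to (6S)-1,5,5-trimethyl-6-[(3E)-3-methylhexa-3,5-dien-1-yl]cyclohex-1-ene F6, and 9-BBN to 9-{(3E)-4-methyl-6-[(1S)-2,6,6-trimethylcyclohex-2-en-1-yl]hex-3-en-1-yl}-9-borabicyclo[3.3.1]nonane F7. Coupling of F7 with 5 [PdCl2(dppf), aq. K3PO4] gives 4-{(3E)-4-methyl-6-[(1S)-2,6,6-trimethylcyclohex-2-en-1-yl]hex-3-en-1-yl}furan-2(5H)-one F8. Reduction with iBu2AlH passes through 4-{(3E)-4-methyl-6-[(1S)-2,6,6-trimethylcyclohex-2-en-1-yl]hex-3-en-1-yl}-2,5-dihydrofuran-2-ol F9 to (2Z)-2-{(3E)-4-methyl-6-[(1S)-2,6,6-trimethylcyclohex-2-en-1-yl]hex-3-en-1-yl}but-2-ene-1,4-diol F10, and acetylation (Ac2O, pyridine, DMAP) gives 11. After the first operation the stereocentre is no longer conjugated to a carbonyl group, so it should survive.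

2. Step 4. What may go wrong: hydrolysis of the vinylogous-anhydride triflate by the aqueous base before transmetalation, protodeboronation or β-hydride elimination of the alkyl group, or hydroboration spilling over to an internal alkene. The fallback sets out from farnesol 1 and returns at butenolide 7, building C1–C4 by enolate alkylation instead of cross-coupling an alkylborane. (2E,6E)-Farnesyl bromide F11 (PBr3, Et2O, 0 °C) alkylates the dianion of ethyl acetoacetate (NaH, then n-BuLi, THF, 0 °C) at its terminal carbon to give ethyl (6E,10E)-7,11,15-trimethyl-3-oxohexadeca-6,10,14-trienoate F12. Chelation-controlled enol triflation (aq. LiOH, Tf2O, toluene) gives ethyl (2Z,6E,10E)-7,11,15-trimethyl-3-(trifluoromethanesulfonyloxy)hexadeca-2,6,10,14-tetraenoate F13. Stille coupling with (tributylstannyl)methanol [Pd(PPh3)4, LiCl, dioxane, 80 °C] gives ethyl (2Z,6E,10E)-3-(hydroxymethyl)-7,11,15-trimethylhexadeca-2,6,10,14-tetraenoate F14, whose hydroxyl lies cis to the ester and which lactonises to 7.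

3. Step 5. What may go wrong: reduction stopping at the lactol, which loses water to a 3-substituted furan on work-up, or conjugate hydride delivery to the butenolide. The fallback sets out from tetraene 3 (through alkylborane 6) and returns at diol 9; C1 and C3' arrive at the alcohol oxidation level, so no lactone has to be reduced. But-2-yne-1,4-diol F15 undergoes syn hydrostannation [Bu3SnH, PdCl2(PPh3)2 cat., THF] to (2E)-2-(tributylstannyl)but-2-ene-1,4-diol F16. Iododestannylation (I2, CH2Cl2, 0 °C) gives (2E)-2-iodobut-2-ene-1,4-diol F17, in which the two hydroxymethyl groups are cis. B-alkyl Suzuki–Miyaura coupling of F17 with 6 [PdCl2(dppf), aq. K3PO4, THF/DMF] should give 9 with retention of the alkene geometry.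

**Further compounds**

F1 | step 7 | (3E)-4-[(1S)-2,6,6-trimethylcyclohex-2-en-1-yl]but-3-en-2-one ((S)-α-ionone) | CC(=O)/C=C/[C@@H]1C(C)=CCCC1(C)C
F2 | step 7 | 4-[(1S)-2,6,6-trimethylcyclohex-2-en-1-yl]butan-2-one | CC(=O)CC[C@@H]1C(C)=CCCC1(C)C
F3 | step 7 | ethyl (2E)-3-methyl-5-[(1S)-2,6,6-trimethylcyclohex-2-en-1-yl]pent-2-enoate | CCOC(=O)/C=C(\C)CC[C@@H]1C(C)=CCCC1(C)C
F4 | step 7 | (2E)-3-methyl-5-[(1S)-2,6,6-trimethylcyclohex-2-en-1-yl]pent-2-en-1-ol | OC/C=C(\C)CC[C@@H]1C(C)=CCCC1(C)C
F5 | step 7 | (2E)-3-methyl-5-[(1S)-2,6,6-trimethylcyclohex-2-en-1-yl]pent-2-enal | O=C/C=C(\C)CC[C@@H]1C(C)=CCCC1(C)C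
F6 | step 7 | (6S)-1,5,5-trimethyl-6-[(3E)-3-methylhexa-3,5-dien-1-yl]cyclohex-1-ene | C=C/C=C(\C)CC[C@@H]1C(C)=CCCC1(C)C
F7 | step 7 | 9-{(3E)-4-methyl-6-[(1S)-2,6,6-trimethylcyclohex-2-en-1-yl]hex-3-en-1-yl}-9-borabicyclo[3.3.1]nonane | B1(CC/C=C(\C)CC[C@@H]3C(C)=CCCC3(C)C)C2CCCC1CCC2
F8 | step 7 | 4-{(3E)-4-methyl-6-[(1S)-2,6,6-trimethylcyclohex-2-en-1-yl]hex-3-en-1-yl}furan-2(5H)-one | O=C1C=C(CC/C=C(\C)CC[C@@H]2C(C)=CCCC2(C)C)CO1
F9 | step 7 | 4-{(3E)-4-methyl-6-[(1S)-2,6,6-trimethylcyclohex-2-en-1-yl]hex-3-en-1-yl}-2,5-dihydrofuran-2-ol | OC1C=C(CC/C=C(\C)CC[C@@H]2C(C)=CCCC2(C)C)CO1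
F10 | step 7 | (2Z)-2-{(3E)-4-methyl-6-[(1S)-2,6,6-trimethylcyclohex-2-en-1-yl]hex-3-en-1-yl}but-2-ene-1,4-diol | OC/C=C(/CC/C=C(\C)CC[C@@H]1C(C)=CCCC1(C)C)CO
F11 | step 4 | (2E,6E)-farnesyl bromide | CC(C)=CCC/C(C)=C/CC/C(C)=C/CBr
F12 | step 4 | ethyl (6E,10E)-7,11,15-trimethyl-3-oxohexadeca-6,10,14-trienoate | CCOC(=O)CC(=O)CC/C=C(\C)CC/C=C(\C)CCC=C(C)C
F13 | step 4 | ethyl (2Z,6E,10E)-7,11,15-trimethyl-3-(trifluoromethanesulfonyloxy)hexadeca-2,6,10,14-tetraenoate | CCOC(=O)/C=C(\OS(=O)(=O)C(F)(F)F)CC/C=C(\C)CC/C=C(\C)CCC=C(C)C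
F14 | step 4 | ethyl (2Z,6E,10E)-3-(hydroxymethyl)-7,11,15-trimethylhexadeca-2,6,10,14-tetraenoate | CCOC(=O)/C=C(\CO)CC/C=C(\C)CC/C=C(\C)CCC=C(C)C
F15 | step 5 | but-2-yne-1,4-diol | OCC#CCO
F16 | step 5 | (2E)-2-(tributylstannyl)but-2-ene-1,4-diol | OC/C=C(/[Sn](CCCC)(CCCC)CCCC)CO
F17 | step 5 | (2E)-2-iodobut-2-ene-1,4-diol | OC/C=C(/I)CO
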